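**Plan**
- Retrosynthetic cuts: first the two O–benzyl bonds of the catechol, then the two C–S bonds on the benzylic carbon attached to C4 and the C5–O(menthyl) bond, and last, in one operation, the bond from C4 to that benzylic carbon and the bond from C3 to the 3,4-dimethoxybenzyl CH2.
- Enabling feature: in the γ-butyrolactone ring (O1, C2=O, C3, C4, C5) the two ArCH2 groups sit trans on neighbouring C3 (α to the carbonyl) and C4 (β), and C5 is a bare CH2. C3–C4 is therefore the former C3=C4 bond of a furan-2(5H)-one, with C4 as acceptor carbon and C3 as enolate carbon, and C5 can have carried a removable acetal oxygen.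
- Forward order: the five-membered ring comes from furfural and is not formed in the key step. A lithiated aryl dithiane is joined to C4 and the enolate is benzylated at C3 in the same flask. The acetal carbon is then reduced to CH2 (the ring opens and recloses on the same carboxyl carbon), sulfur is removed and the benzyl ethers are cleaved.
- Stereochemistry: (−)-menthol fixes C5 as R through crystallisation of one acetal epimer. C5 sends the nucleophile to the opposite face at C4, and C4 sends the bromide to the opposite face at C3, giving 3R,4R. The C5 centre is then erased.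

Key step: step 5

Remark: 3,4-bis(benzyloxy)benzaldehyde is taken as a purchased material; benzyl ethers are chosen for the catechol because they tolerate n-BuLi at low temperature and KOH/NaBH4 and are removed last under neutral hydrogenolysis.

**Step 1**
Reactants: 1 furfural
Product: 3 5-hydroxyfuran-2(5H)-one (racemic), via furfural endoperoxide 2 (not isolated)
Conditions: O2, hν (visible), rose bengal disodium salt (C20H2Cl4I4Na2O5, cat.), MeOH, 20 °C
Reagents that add atoms: oxygen, O=O
Why: Dye-sensitised singlet-oxygen [4+2] cycloaddition to the furan should give endoperoxide 2, whose methanolysis expels the formyl carbon as methyl formate and leaves the γ-hydroxybutenolide; C5 is a freely epimerising hemiacetal, so no stereocontrol is needed here.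

**Step 2**
Reactants: 3 5-hydroxyfuran-2(5H)-one; 4 (−)-menthol
Product: 5 (5R)-5-[(1R,2S,5R)-menthyl]oxyfuran-2(5H)-one
Conditions: p-toluenesulfonic acid (cat.), toluene, reflux, Dean–Stark; crystallisation from petroleum ether, −20 °C; mother liquor re-equilibrated with the acid and recrystallised
Reagents that add atoms: none
Why: Acid-catalysed acetalisation of the pseudo-acid should give both C5 epimers, which interconvert through the oxocarbenium ion, and the 5R epimer is the one expected to crystallise, so C5 is set by crystallisation-driven equilibration against the fixed menthyl stereocentres.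

**Step 3**
Reactants: 6 3,4-bis(benzyloxy)benzaldehyde
Product: 7 2-[3,4-bis(benzyloxy)phenyl]-1,3-dithiane
Conditions: propane-1,3-dithiol, I2 (cat.), CH2Cl2, rt
Reagents that add atoms: propane-1,3-dithiol, SCCCS
Why: Lewis-acid-catalysed dithioacetalisation of an aromatic aldehyde (Corey–Seebach dithiane formation) should mask the future C4 benzylic carbon as an acyl-anion equivalent, and the mild iodine catalyst should spare the benzyl ethers.

**Step 4**
Reactants: 8 3,4-dimethoxybenzyl alcohol
Product: 9 3,4-dimethoxybenzyl bromide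
Conditions: PBr3 (0.4 equiv), Et2O, 0 °C; used at once
Reagents that add atoms: phosphorus tribromide, BrP(Br)Br
Why: SN2 displacement of the phosphite-activated hydroxyl by bromide should convert the electron-rich benzylic alcohol into the bromide, which is used fresh because it tends to self-condense on storage.

**Step 5**
Reactants: 7 2-[3,4-bis(benzyloxy)phenyl]-1,3-dithiane; 5 (5R)-5-[(1R,2S,5R)-menthyl]oxyfuran-2(5H)-one; 9 3,4-dimethoxybenzyl bromide
Product: 12 (3R,4R,5R)-4-{2-[3,4-bis(benzyloxy)phenyl]-1,3-dithian-2-yl}-3-(3,4-dimethoxybenzyl)-5-[(1R,2S,5R)-menthyl]oxydihydrofuran-2(3H)-one, via lithiated dithiane 10 (not isolated), via lithium enolate 11 (not isolated)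
Conditions: 7, n-BuLi, THF, −78 to −20 °C; then 5, −78 °C; then 9, −78 °C to rt
Reagents that add atoms: none
Why: n-BuLi removes the C2 proton of 7 to give the sulfur-stabilised benzylic carbanion 10, which adds to C4 of butenolide 5 in a conjugate sense (a soft, hindered anion prefers the β-carbon to the lactone carbonyl), and the lithium enolate 11 is then benzylated on carbon at C3 by SN2 displacement on bromide 9. The closest known reaction type is the one-flask Michael addition–enolate alkylation of 5-alkoxyfuran-2(5H)-ones with 2-aryl-2-lithio-1,3-dithianes and benzylic halides. No ring is closed: the lactone is present beforehand and only the C4–C(dithiane) and C3–CH2Ar bonds are made. The C4 centre is controlled by the C5 acetal centre, because the anion approaches the flat butenolide on the face away from the menthyloxy group, which should give 4R. The C3 centre is controlled by C4, because the bromide reaches the enolate on the face away from the bulky dithianyl group, which should give the 3,4-trans (3R) arrangement. The step needs 1,4- over 1,2-addition, C- over O-alkylation and no reversal of the Michael addition; the delocalised dithiane anion, the lithium counter-ion in THF with a reactive benzylic bromide, and holding the mixture at −78 °C until the bromide is in should secure these.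

**Step 6**
Reactants: 12 (3R,4R,5R)-4-{2-[3,4-bis(benzyloxy)phenyl]-1,3-dithian-2-yl}-3-(3,4-dimethoxybenzyl)-5-[(1R,2S,5R)-menthyl]oxydihydrofuran-2(3H)-one
Product: 15 (3R,4R)-4-{2-[3,4-bis(benzyloxy)phenyl]-1,3-dithian-2-yl}-3-(3,4-dimethoxybenzyl)dihydrofuran-2(3H)-one, via formyl carboxylate 13 (not isolated), via hydroxy carboxylate 14 (not isolated)
Conditions: NaBH4 (excess), KOH, THF/EtOH/H2O, 0 °C to rt; then aq. HCl to pH 1, rt
Reagents that add atoms: potassium hydroxide, [K+].[OH-] (its oxygen enters the carboxylate and can remain as the lactone carbonyl oxygen after reclosure)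
Why: Hydroxide should open the acylal-type lactone, the exposed hemiacetal should collapse with loss of menthol to aldehyde 13, NaBH4 should reduce it at once to 14 and acid should close the γ-lactone on the original C2 carboxyl (saponification, borohydride reduction, lactonisation); C3 lies α to a non-enolising carboxylate and C4 is protected by fast hydride capture of the aldehyde, so both centres should be kept while the C5 centre is erased.

**Step 7**
Reactants: 15 (3R,4R)-4-{2-[3,4-bis(benzyloxy)phenyl]-1,3-dithian-2-yl}-3-(3,4-dimethoxybenzyl)dihydrofuran-2(3H)-one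
Product: 16 (3R,4R)-4-[3,4-bis(benzyloxy)benzyl]-3-(3,4-dimethoxybenzyl)dihydrofuran-2(3H)-one
Conditions: Raney Ni (W-2), EtOH, reflux
Reagents that add atoms: none
Why: Raney-nickel hydrogenolysis of the two benzylic C–S bonds (Mozingo-type desulfurisation) should turn the dithiane carbon into the C4 benzylic CH2 without touching the lactone or the C3 and C4 centres, and any benzyl ether lost here is of no consequence because step 8 removes them all.

**Step 8**
Reactants: 16 (3R,4R)-4-[3,4-bis(benzyloxy)benzyl]-3-(3,4-dimethoxybenzyl)dihydrofuran-2(3H)-one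
Product: 17 (3R,4R)-4-(3,4-dihydroxybenzyl)-3-(3,4-dimethoxybenzyl)dihydrofuran-2(3H)-one
Conditions: H2 (1 atm), 10% Pd/C, EtOAc/EtOH, rt
Reagents that add atoms: none
Why: Palladium-catalysed hydrogenolysis of the two benzyl aryl ethers should free the catechol under neutral conditions that leave the methyl ethers, the lactone and both stereocentres untouched.

**Compound list**
1 | furfural | O=Cc1ccco1 | starting material
2 | 2,3,7-trioxabicyclo[2.2.1]hept-5-ene-1-carbaldehyde (furfural endoperoxide, racemic) | O=CC12OOC(C=C1)O2 | intermediate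
3 | 5-hydroxyfuran-2(5H)-one (racemic) | O=C1C=CC(O)O1 | intermediate
4 | (−)-menthol, (1R,2S,5R)-2-isopropyl-5-methylcyclohexan-1-ol | C[C@@H]1CC[C@H]([C@@H](C1)O)C(C)C | starting material
5 | (5R)-5-[(1R,2S,5R)-menthyl]oxyfuran-2(5H)-one (menthyl = 2-isopropyl-5-methylcyclohexyl) | O=C1C=C[C@H](O[C@@H]2C[C@H](C)CC[C@H]2C(C)C)O1 | intermediate
6 | 3,4-bis(benzyloxy)benzaldehyde | O=Cc1ccc(OCc2ccccc2)c(OCc2ccccc2)c1 | starting material
7 | 2-[3,4-bis(benzyloxy)phenyl]-1,3-dithiane | C1CSC(SC1)c1ccc(OCc2ccccc2)c(OCc2ccccc2)c1 | intermediate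
8 | 3,4-dimethoxybenzyl alcohol | COc1ccc(CO)cc1OC | starting material
9 | 3,4-dimethoxybenzyl bromide | COc1ccc(CBr)cc1OC | intermediate
10 | 2-[3,4-bis(benzyloxy)phenyl]-2-lithio-1,3-dithiane | [Li]C1(SCCCS1)c1ccc(OCc2ccccc2)c(OCc2ccccc2)c1 | intermediate
11 | lithium (4R,5R)-4-{2-[3,4-bis(benzyloxy)phenyl]-1,3-dithian-2-yl}-5-[(1R,2S,5R)-menthyl]oxy-4,5-dihydrofuran-2-olate | [Li]OC1=C[C@@H](C2(SCCCS2)c2ccc(OCc3ccccc3)c(OCc3ccccc3)c2)[C@H](O[C@@H]2C[C@H](C)CC[C@H]2C(C)C)O1 | intermediate
12 | (3R,4R,5R)-4-{2-[3,4-bis(benzyloxy)phenyl]-1,3-dithian-2-yl}-3-(3,4-dimethoxybenzyl)-5-[(1R,2S,5R)-menthyl]oxydihydrofuran-2(3H)-one | COc1ccc(C[C@H]2C(=O)O[C@@H](O[C@@H]3C[C@H](C)CC[C@H]3C(C)C)[C@@H]2C2(SCCCS2)c2ccc(OCc3ccccc3)c(OCc3ccccc3)c2)cc1OC | intermediate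
13 | potassium (2R,3R)-3-{2-[3,4-bis(benzyloxy)phenyl]-1,3-dithian-2-yl}-2-(3,4-dimethoxybenzyl)-4-oxobutanoate | COc1ccc(C[C@@H](C(=O)[O-])[C@H](C=O)C2(SCCCS2)c2ccc(OCc3ccccc3)c(OCc3ccccc3)c2)cc1OC.[K+] | intermediate
14 | potassium (2R,3R)-3-{2-[3,4-bis(benzyloxy)phenyl]-1,3-dithian-2-yl}-2-(3,4-dimethoxybenzyl)-4-hydroxybutanoate | COc1ccc(C[C@@H](C(=O)[O-])[C@H](CO)C2(SCCCS2)c2ccc(OCc3ccccc3)c(OCc3ccccc3)c2)cc1OC.[K+] | intermediate
15 | (3R,4R)-4-{2-[3,4-bis(benzyloxy)phenyl]-1,3-dithian-2-yl}-3-(3,4-dimethoxybenzyl)dihydrofuran-2(3H)-one | COc1ccc(C[C@H]2C(=O)OC[C@@H]2C2(SCCCS2)c2ccc(OCc3ccccc3)c(OCc3ccccc3)c2)cc1OC | intermediate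
16 | (3R,4R)-4-[3,4-bis(benzyloxy)benzyl]-3-(3,4-dimethoxybenzyl)dihydrofuran-2(3H)-one | COc1ccc(C[C@H]2C(=O)OC[C@@H]2Cc2ccc(OCc3ccccc3)c(OCc3ccccc3)c2)cc1OC | intermediate
17 | (3R,4R)-4-(3,4-dihydroxybenzyl)-3-(3,4-dimethoxybenzyl)dihydrofuran-2(3H)-one | COc1ccc(C[C@H]2C(=O)OC[C@@H]2Cc2ccc(O)c(O)c2)cc1OC | target

**Totals**
Total step count: 8. Longest linear sequence: 6 steps (1, 2, 5, 6, 7, 8, from furfural).

**Steps most likely to fail**

Step 5. The coupling may suffer from attack at the lactone carbonyl or proton abstraction at C5 instead of conjugate addition, from reversal of the Michael addition on warming, or from incomplete or oxygen-directed trapping of the enolate. The fallback separates the two bond formations and sets out from 5 and 7. Anion 10 is added to 5 in THF at −78 °C and enolate 11 is protonated cold with aqueous NH4Cl, which should allow isolation of the Michael adduct (4R,5R)-4-{2-[3,4-bis(benzyloxy)phenyl]-1,3-dithian-2-yl}-5-[(1R,2S,5R)-menthyl]oxydihydrofuran-2(3H)-one F1. This is re-enolised with LiN(iPr)2 in THF at −78 °C (giving 11 again) and alkylated with 9 in the presence of DMPU (N,N'-dimethylpropyleneurea), anti to the C4 group, so the route is rejoined at 12.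

Step 6. The aldehyde released on ring opening may enolise before hydride reaches it, which would epimerise the carbon bearing the dithiane or eliminate sulfur from the neighbouring carbon, and the crowded lactone may open slowly. The fallback reverses the order of sulfur removal and acetal reduction and sets out from 12. Desulfurisation with Ni2B generated from NiCl2·6H2O and NaBH4 in MeOH/THF at 0 °C should give the 5-menthyloxy dibenzyl lactone F2, whose C4 substituent is now a plain benzyl group. Treatment with NaBH4/KOH in aqueous EtOH should pass through the potassium formyl carboxylate F3 and the potassium hydroxy carboxylate F4, and acidification with HCl closes the lactone. The route is rejoined at 16 and compound 15 is bypassed.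

Step 7. Cleavage of the second C–S bond may stall, or the benzyl ethers may be lost unevenly on nickel, leaving mixtures and sulfur residues that deactivate the palladium of step 8. The fallback removes sulfur by hydrolysis instead of hydrogenolysis and sets out from 15. MeI and CaCO3 in aqueous MeCN at 50 °C should unmask the aryl ketone (3R,4R)-4-[3,4-bis(benzyloxy)benzoyl]-3-(3,4-dimethoxybenzyl)dihydrofuran-2(3H)-one F5, in which the trans arrangement is the thermodynamically preferred one. Hydrogenation of F5 over 10% Pd/C in AcOH with a trace of HClO4 should reduce the benzylic carbonyl to CH2 and cleave both benzyl ethers in one operation. The route is rejoined at 17 and compound 16 is bypassed.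

**Further compounds**
F1 | step 5 | (4R,5R)-4-{2-[3,4-bis(benzyloxy)phenyl]-1,3-dithian-2-yl}-5-[(1R,2S,5R)-menthyl]oxydihydrofuran-2(3H)-one | O=C1C[C@@H](C2(SCCCS2)c2ccc(OCc3ccccc3)c(OCc3ccccc3)c2)[C@H](O[C@@H]2C[C@H](C)CC[C@H]2C(C)C)O1
F2 | step 6 | (3R,4R,5R)-4-[3,4-bis(benzyloxy)benzyl]-3-(3,4-dimethoxybenzyl)-5-[(1R,2S,5R)-menthyl]oxydihydrofuran-2(3H)-one | COc1ccc(C[C@H]2C(=O)O[C@@H](O[C@@H]3C[C@H](C)CC[C@H]3C(C)C)[C@@H]2Cc2ccc(OCc3ccccc3)c(OCc3ccccc3)c2)cc1OC
F3 | step 6 | potassium (2R,3R)-3-[3,4-bis(benzyloxy)benzyl]-2-(3,4-dimethoxybenzyl)-4-oxobutanoate | COc1ccc(C[C@@H](C(=O)[O-])[C@H](C=O)Cc2ccc(OCc3ccccc3)c(OCc3ccccc3)c2)cc1OC.[K+]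
F4 | step 6 | potassium (2R,3R)-3-[3,4-bis(benzyloxy)benzyl]-2-(3,4-dimethoxybenzyl)-4-hydroxybutanoate | COc1ccc(C[C@@H](C(=O)[O-])[C@H](CO)Cc2ccc(OCc3ccccc3)c(OCc3ccccc3)c2)cc1OC.[K+]
F5 | step 7 | (3R,4R)-4-[3,4-bis(benzyloxy)benzoyl]-3-(3,4-dimethoxybenzyl)dihydrofuran-2(3H)-one | COc1ccc(C[C@H]2C(=O)OC[C@@H]2C(=O)c2ccc(OCc3ccccc3)c(OCc3ccccc3)c2)cc1OC
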